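**Plan**

- Cuts: (i) the C(sp)–C(sp2) bond of the enyne, giving alkynyl dioxane acid 13 and (E)-vinyl iodide 17; (ii) the ring bond O1–C6, which opens the only ring to an acyclic α-methoxy hydroperoxide enal; (iii) O2–C3 and C3–OCH3, back to a 1,1-disubstituted alkene; (iv) the bonds at that carbon, back to hex-5-ynoic acid and a three-carbon Grignard reagent.
- Enabling feature: in the 1,2-dioxane (O1, O2, C3–C6), O1 sits on C6, which is β to the carboxyl carbon of the acetic acid arm, so O1–C6 is a conjugate-addition retron. C3 carries O2 and OCH3, so it is the methanol adduct of a carbonyl oxide.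
- Forward: the C12 enal chain is built linearly, ozonolysis in methanol installs the hydroperoxy ketal, and the dioxane ring is closed by an amine-catalysed 6-exo-trig peroxy-Michael addition. The aldehyde is then oxidised, C3 is equilibrated, and the side chain is joined last.
- Stereochemistry: C6 (S) comes from the chiral amine catalyst. C3 (R) comes from acid-catalysed anomeric equilibration (OCH3 axial, both carbon substituents equatorial). The (E)-alkene comes from a Takai olefination and is retained in the coupling.

Key step: step 7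

Remark: ring atoms are numbered O1, O2, C3 (methoxy ketal carbon), C4, C5, C6 (carbon bearing the CH2CO2H arm); the sense of induction in step 7 is taken from the face-shielding model for diarylprolinol silyl ether iminium ions, and the enantiomeric catalyst is equally available should the sense prove opposite.

**Route**

Step 1
Reactants: 1 hex-5-ynoic acid
Product: 3 N-methoxy-N-methylhex-5-ynamide, via acylimidazole 2 (not isolated)
Conditions: 1,1'-carbonyldiimidazole (1.1 equiv), CH2Cl2, rt, 1 h; then MeNH(OMe)·HCl (1.2 equiv), rt
Reagents that add atoms: 1,1'-carbonyldiimidazole, O=C(n1ccnc1)n1ccnc1 (imidazolyl group of intermediate 2 only); N,O-dimethylhydroxylamine hydrochloride, CNOC.Cl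
Why: Weinreb amide formation through an acylimidazole is routine for an unhindered acid and leaves the terminal alkyne untouched.

Step 2
Reactants: 3 N-methoxy-N-methylhex-5-ynamide; 4 [2-(1,3-dioxolan-2-yl)ethyl]magnesium bromide
Product: 5 1-(1,3-dioxolan-2-yl)oct-7-yn-3-one
Conditions: 4 (2.3 equiv, 0.5 M in THF), THF, 0 °C → rt; sat. aq. NH4Cl
Reagents that add atoms: none
Why: Weinreb ketone synthesis, in which the chelated magnesium adduct stops at the ketone stage; one extra equivalent of 4 is consumed by the alkyne C–H and the dioxolane should survive the NH4Cl quench.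

Step 3
Reactants: 5 1-(1,3-dioxolan-2-yl)oct-7-yn-3-one
Product: 6 2-(3-methylideneoct-7-yn-1-yl)-1,3-dioxolane
Conditions: Ph3PCH3Br (1.5 equiv), KOtBu (1.4 equiv), THF, 0 °C → rt
Reagents that add atoms: methyltriphenylphosphonium bromide, C[P+](c1ccccc1)(c1ccccc1)c1ccccc1.[Br-]
Why: Wittig methylenation of an unhindered dialkyl ketone should give the 1,1-disubstituted alkene that later delivers the carbonyl oxide at C3.

Step 4
Reactants: 6 2-(3-methylideneoct-7-yn-1-yl)-1,3-dioxolane
Product: 7 4-methylidenenon-8-ynal
Conditions: 1 M aq. HCl, THF, rt → 40 °C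
Reagents that add atoms: water, O
Why: Acid-catalysed acetal hydrolysis; the isolated alkene and alkyne are inert to dilute aqueous acid at this temperature.

Step 5
Reactants: 7 4-methylidenenon-8-ynal
Product: 8 (2E)-6-methylideneundec-2-en-10-ynal
Conditions: Ph3P=CHCHO (1.2 equiv), toluene, 80 °C
Reagents that add atoms: (triphenylphosphoranylidene)acetaldehyde, O=CC=P(c1ccccc1)(c1ccccc1)c1ccccc1
Why: Wittig olefination with a formyl-stabilised ylide should give the (E)-enal selectively, and a small excess of ylide limits a second homologation.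

Step 6
Reactants: 8 (2E)-6-methylideneundec-2-en-10-ynal
Product: 10 (2E)-6-hydroperoxy-6-methoxyundec-2-en-10-ynal (racemic), via carbonyl oxide 9 (not isolated)
Conditions: O3/O2 (1.0 equiv, Sudan Red 7B end point), CH2Cl2/MeOH 4:1, −78 °C; N2 purge; concentrate below 20 °C
Reagents that add atoms: ozone, [O-][O+]=O; methanol, CO
Why: Criegee ozonolysis with methanol trapping, in which ozone should attack the electron-rich 1,1-dialkyl alkene much faster than the enal C=C or the alkyne (as in selective cleavage of an isopropenyl group beside an enone), the primary ozonide splits to the more substituted carbonyl oxide plus formaldehyde, and methanol adds to give the α-methoxy hydroperoxide; the ketal carbon forms racemic and is corrected in step 9.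

Step 7
Reactants: 10 (2E)-6-hydroperoxy-6-methoxyundec-2-en-10-ynal (racemic)
Product: 11 2-[(3RS,6S)-3-methoxy-3-(pent-4-yn-1-yl)-1,2-dioxan-6-yl]acetaldehyde (both C3 epimers)
Conditions: (R)-2-{bis[3,5-bis(trifluoromethyl)phenyl][(trimethylsilyl)oxy]methyl}pyrrolidine (20 mol %), 4-nitrobenzoic acid (20 mol %), toluene (0.02 M), −20 → 0 °C; short silica plug, used at once
Reagents that add atoms: none
Why: Proposed new method: the amine condenses with the enal to an (E), s-trans iminium ion, the tethered α-methoxy hydroperoxide oxygen adds to its β-carbon (the future C6), and protonation and hydrolysis of the resulting enamine release aldehyde 11 and the catalyst. The closest known reaction types are the intermolecular iminium-catalysed enantioselective conjugate peroxidation of enals by alkyl hydroperoxides and the base-mediated racemic cyclisation of hydroperoxy ketals onto enoates; the intramolecular catalytic asymmetric version is new. The 1,2-dioxane closes by a 6-exo-trig oxa-Michael addition (O1–C6 bond) through a chair-like transition state. C6 is set by the catalyst, whose bis(aryl)(silyloxy)methyl group blocks one face of the iminium ion so that the (R)-catalyst should expose the face leading to (6S); C3 is not controlled here, because both enantiomers of 10 cyclise, and it is set in step 9. The step needs conjugate addition rather than 1,2-addition or collapse of the peroxy enamine to an epoxide: intramolecular 1,2-addition would need an eight-membered ring spanning the (E)-alkene, the acid co-catalyst should protonate the enamine quickly, and high dilution suppresses intermolecular addition.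

Step 8
Reactants: 11 2-[(3RS,6S)-3-methoxy-3-(pent-4-yn-1-yl)-1,2-dioxan-6-yl]acetaldehyde
Product: 12 2-[(3RS,6S)-3-methoxy-3-(pent-4-yn-1-yl)-1,2-dioxan-6-yl]acetic acid (both C3 epimers)
Conditions: NaClO2 (3 equiv), NaH2PO4 (3 equiv), 2-methylbut-2-ene (15 equiv), tBuOH/H2O 4:1, 0 °C
Reagents that add atoms: sodium chlorite, [Na+].[O-]Cl=O
Why: Pinnick oxidation at about pH 4 should convert the aldehyde to the acid without enolisation, so the β-peroxy carbonyl unit cannot lose the peroxide by retro-Michael reaction, and the scavenger protects the alkyne from HOCl.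

Step 9
Reactants: 12 2-[(3RS,6S)-3-methoxy-3-(pent-4-yn-1-yl)-1,2-dioxan-6-yl]acetic acid
Product: 13 2-[(3R,6S)-3-methoxy-3-(pent-4-yn-1-yl)-1,2-dioxan-6-yl]acetic acid
Conditions: camphorsulfonic acid (10 mol %), MeOH (3 equiv), CH2Cl2, 0 °C → rt
Reagents that add atoms: methanol, CO
Why: Acid-catalysed ketal exchange (anomerisation) through the peroxycarbenium ion should equilibrate C3 only, and the (3R,6S) isomer is favoured because it alone has OCH3 axial (anomeric effect with O2) with the pentynyl chain and the acetic acid arm both equatorial; C6 is untouched.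

Step 10
Reactants: 14 dec-9-en-1-ol
Product: 15 10-hydroxydecan-2-one
Conditions: PdCl2 (10 mol %), CuCl (1 equiv), O2 (1 atm), DMF/H2O 7:1, rt
Reagents that add atoms: water, O
Why: Tsuji–Wacker oxidation, in which Markovnikov hydroxypalladation of the terminal alkene gives the methyl ketone and the remote primary alcohol is tolerated.

Step 11
Reactants: 15 10-hydroxydecan-2-one
Product: 16 9-oxodecanal
Conditions: Dess–Martin periodinane (1.2 equiv), NaHCO3, CH2Cl2, 0 °C → rt
Reagents that add atoms: none
Why: Dess–Martin oxidation of the primary alcohol should stop at the aldehyde and leave the ketone alone.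

Step 12
Reactants: 16 9-oxodecanal
Product: 17 (10E)-11-iodoundec-10-en-2-one
Conditions: CrCl2 (6 equiv), CHI3 (2 equiv), THF/1,4-dioxane 1:6, 0 °C → rt
Reagents that add atoms: iodoform, IC(I)I
Why: Takai olefination, in which the geminal dichromium carbenoid should add to the aldehyde in preference to the methyl ketone and eliminate to the (E)-vinyl iodide.

Step 13
Reactants: 13 2-[(3R,6S)-3-methoxy-3-(pent-4-yn-1-yl)-1,2-dioxan-6-yl]acetic acid; 17 (10E)-11-iodoundec-10-en-2-one
Product: 18 2-[(3R,6S)-3-methoxy-3-[(6E)-15-oxohexadec-6-en-4-yn-1-yl]-1,2-dioxan-6-yl]acetic acid (target)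
Conditions: PdCl2(PPh3)2 (5 mol %), CuI (10 mol %), Et3N (5 equiv), degassed THF, rt; pH 4 buffer work-up
Reagents that add atoms: none
Why: Sonogashira coupling should join the terminal alkyne to the vinyl iodide with retention of the (E) geometry; the acid travels as its ammonium carboxylate, which disfavours base-induced loss of the β-peroxide, and peroxyketal 1,2-dioxanes have close precedent for surviving palladium cross-coupling at room temperature.

**Compound list**

1 | hex-5-ynoic acid | C#CCCCC(=O)O | starting material
2 | 1-(1H-imidazol-1-yl)hex-5-yn-1-one | C#CCCCC(=O)n1ccnc1 | intermediate (not isolated)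
3 | N-methoxy-N-methylhex-5-ynamide | C#CCCCC(=O)N(C)OC | intermediate
4 | [2-(1,3-dioxolan-2-yl)ethyl]magnesium bromide (0.5 M in THF) | Br[Mg]CCC1OCCO1 | starting material
5 | 1-(1,3-dioxolan-2-yl)oct-7-yn-3-one | C#CCCCC(=O)CCC1OCCO1 | intermediate
6 | 2-(3-methylideneoct-7-yn-1-yl)-1,3-dioxolane | C#CCCCC(=C)CCC1OCCO1 | intermediate
7 | 4-methylidenenon-8-ynal | C#CCCCC(=C)CCC=O | intermediate
8 | (2E)-6-methylideneundec-2-en-10-ynal | C#CCCCC(=C)CC/C=C/C=O | intermediate
9 | carbonyl oxide of (2E)-6-oxoundec-2-en-10-ynal | C#CCCCC(=[O+][O-])CC/C=C/C=O | intermediate (not isolated)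
10 | (2E)-6-hydroperoxy-6-methoxyundec-2-en-10-ynal, racemic | C#CCCCC(OC)(OO)CC/C=C/C=O | intermediate
11 | 2-[(3RS,6S)-3-methoxy-3-(pent-4-yn-1-yl)-1,2-dioxan-6-yl]acetaldehyde | COC1(CCCC#C)CC[C@@H](CC=O)OO1 | intermediate
12 | 2-[(3RS,6S)-3-methoxy-3-(pent-4-yn-1-yl)-1,2-dioxan-6-yl]acetic acid | COC1(CCCC#C)CC[C@@H](CC(=O)O)OO1 | intermediate
13 | 2-[(3R,6S)-3-methoxy-3-(pent-4-yn-1-yl)-1,2-dioxan-6-yl]acetic acid | CO[C@@]1(CCCC#C)CC[C@@H](CC(=O)O)OO1 | intermediate
14 | dec-9-en-1-ol | C=CCCCCCCCCO | starting material
15 | 10-hydroxydecan-2-one | CC(=O)CCCCCCCCO | intermediate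
16 | 9-oxodecanal | CC(=O)CCCCCCCC=O | intermediate
17 | (10E)-11-iodoundec-10-en-2-one | CC(=O)CCCCCCC/C=C/I | intermediate
18 | 2-[(3R,6S)-3-methoxy-3-[(6E)-15-oxohexadec-6-en-4-yn-1-yl]-1,2-dioxan-6-yl]acetic acid | CO[C@@]1(CCCC#C/C=C/CCCCCCCC(C)=O)CC[C@@H](CC(=O)O)OO1 | target

**Step count**

Total: 13 steps. Longest linear sequence: 10 steps (steps 1–9, then step 13).

**Steps most likely to fail**

Step 7 (proposed new method). The peroxy enamine may collapse to an epoxide with O–O cleavage, one enantiomer of the racemic hydroperoxy ketal may cyclise poorly, or facial selectivity may be low. The fallback uses known chemistry, sets out from enal 8 and comes back at acid 13. Enal 8 is treated with 2-methoxypropan-2-yl hydroperoxide under the same (R)-amine catalyst, the known intermolecular enantioselective conjugate peroxidation of enals, to give (3S)-3-[(2-methoxypropan-2-yl)peroxy]-6-methylideneundec-10-ynal F1. Pinnick oxidation gives (3S)-3-[(2-methoxypropan-2-yl)peroxy]-6-methylideneundec-10-ynoic acid F2. Ozonolysis of the 1,1-disubstituted alkene in CH2Cl2 with pyridine at −78 °C gives (3S)-3-[(2-methoxypropan-2-yl)peroxy]-6-oxoundec-10-ynoic acid F3. Camphorsulfonic acid in CH2Cl2/MeOH then removes the peroxyketal protecting group to give (3S)-3-hydroperoxy-6-oxoundec-10-ynoic acid F4, which should close onto the ketone to 2-[(3RS,6S)-3-hydroxy-3-(pent-4-yn-1-yl)-1,2-dioxan-6-yl]acetic acid F5 and exchange OH for OCH3 under the same anomeric control to give 13. In this fallback the ring closes by peroxyhemiketal formation rather than by conjugate addition.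

Step 6. Ozone may also attack the enal double bond or the alkyne, or the carbonyl oxide may add to the free aldehyde in place of methanol. The fallback sets out from aldehyde 7 and comes back at hydroperoxide 10. Aldehyde 7, which has no conjugated alkene, is ozonised in CH2Cl2/MeOH at −78 °C to give 4-hydroperoxy-4-methoxynon-8-ynal F6, which should rest as its cyclic peroxyhemiacetal 6-methoxy-6-(pent-4-yn-1-yl)-1,2-dioxan-3-ol F7. Wittig olefination of this ring-chain mixture with Ph3P=CHCHO in CH2Cl2 at 40 °C then gives 10, so the enal is made only after the oxidation.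

Step 13. The O–O bond may be reduced by single-electron transfer from copper or by the palladium/phosphine system, or the copper acetylide may homocouple. The fallback sets out from acid 13 and aldehyde 16 and comes back at target 18. Acid 13 is brominated at the alkyne terminus (N-bromosuccinimide, AgNO3 10 mol %, acetone, rt) to give 2-[(3R,6S)-3-(5-bromopent-4-yn-1-yl)-3-methoxy-1,2-dioxan-6-yl]acetic acid F8. Aldehyde 16 is converted by the boron variant of the Takai olefination (CrCl2, Cl2CHB(pin), LiI, THF) into (10E)-11-(4,4,5,5-tetramethyl-1,3,2-dioxaborolan-2-yl)undec-10-en-2-one F9. A copper-free and amine-free Suzuki–Miyaura coupling of F8 with F9 (Pd(PPh3)4 5 mol %, Cs2CO3, THF/H2O, rt) should then give 18.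

**Further compounds**

F1 | step 7 | (3S)-3-[(2-methoxypropan-2-yl)peroxy]-6-methylideneundec-10-ynal | C#CCCCC(=C)CC[C@@H](CC=O)OOC(C)(C)OC
F2 | step 7 | (3S)-3-[(2-methoxypropan-2-yl)peroxy]-6-methylideneundec-10-ynoic acid | C#CCCCC(=C)CC[C@@H](CC(=O)O)OOC(C)(C)OC
F3 | step 7 | (3S)-3-[(2-methoxypropan-2-yl)peroxy]-6-oxoundec-10-ynoic acid | C#CCCCC(=O)CC[C@@H](CC(=O)O)OOC(C)(C)OC
F4 | step 7 | (3S)-3-hydroperoxy-6-oxoundec-10-ynoic acid | C#CCCCC(=O)CC[C@@H](CC(=O)O)OO
F5 | step 7 | 2-[(3RS,6S)-3-hydroxy-3-(pent-4-yn-1-yl)-1,2-dioxan-6-yl]acetic acid | OC1(CCCC#C)CC[C@@H](CC(=O)O)OO1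
F6 | step 6 | 4-hydroperoxy-4-methoxynon-8-ynal | C#CCCCC(OC)(OO)CCC=O
F7 | step 6 | 6-methoxy-6-(pent-4-yn-1-yl)-1,2-dioxan-3-ol | COC1(CCCC#C)CCC(O)OO1
F8 | step 13 | 2-[(3R,6S)-3-(5-bromopent-4-yn-1-yl)-3-methoxy-1,2-dioxan-6-yl]acetic acid | CO[C@@]1(CCCC#CBr)CC[C@@H](CC(=O)O)OO1
F9 | step 13 | (10E)-11-(4,4,5,5-tetramethyl-1,3,2-dioxaborolan-2-yl)undec-10-en-2-one | CC(=O)CCCCCCC/C=C/B1OC(C)(C)C(C)(C)O1
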